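**Retrosynthetic overview**

1. Target 16 ⇐ O-acetylation of hydroxyquinone 15 ⇐ alkaline hydrolysis of the vinylogous ester 14 ⇐ oxidation at C4 of the 2-methoxy-1-naphthol 13.
2. 13 ⇐ isocoumarin 9 + methoxymethyllithium (key step): the ring oxygen of the lactone is exchanged for the oxygen-bearing carbon C2; acyl substitution at C1 opens the pyranone, and an aldol condensation joins C2 to the isopropyl-bearing C3 and closes the carbocycle.
3. Enabling feature: in the quinone ring C1(=O)–C2(O)–C3(iPr)–C4–C4a–C8a, the five atoms other than C2 are exactly the carbon atoms of the pyranone ring of a 3-isopropylisocoumarin (lactone carbonyl C1 on C8a, enol carbon C3, C4, C4a). C2 lies between two carbonyl-level carbons, C1 and C3, which are 1,5-related through the benzo ring, so a one-carbon oxygenated nucleophile can be spliced in as the enolisable α-carbon of C1 and condensed onto C3.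
4. 9 ⇐ carboxylate-directed C–H acylmethylation/lactonisation of benzoic acid 3 with sulfoxonium ylide 7; 3 ⇐ lateral alkylation of the dianion of 2,3-dimethylbenzoic acid 1 with the homoallylic bromide 2.
5. Ring order: benzene ring (bought) → pyranone ring (step 3) → carbocyclic ring that replaces the pyranone (step 4) → quinone by oxidation (step 5).

Key step: step 4

Assumption: the target has no stereocentre and no stereogenic double bond, so names and SMILES carry no descriptors; compounds 1, 2, 4, 5 and 10 are taken as commercial.

**Route**

Step 1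
Reactants: 1 2,3-dimethylbenzoic acid; 2 4-bromo-2-methylbut-1-ene
Product: 3 3-methyl-2-(4-methylpent-4-en-1-yl)benzoic acid
Conditions: LiN(iPr)2 (LDA, 2.2 equiv), THF, −78 → 0 °C; then 2, −78 °C → rt; cold 1 M HCl work-up
Reagents that add atoms: none
Why: Lateral (benzylic) lithiation of the o-toluate dianion should occur only at the 2-methyl group, the one conjugated with the carboxylate, and the carbanion is then alkylated by the primary bromide in an SN2 reaction.

Step 2
Reactants: 4 trimethylsulfoxonium iodide; 5 2-methylpropanoyl chloride
Product: 7 1-[dimethyl(oxo)-λ6-sulfanylidene]-3-methylbutan-2-one, via dimethylsulfoxonium methylide 6 (not isolated)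
Conditions: 4 (3 equiv), KOtBu (3 equiv), THF, reflux, 2 h; then 5 (1 equiv), 0 °C → rt
Reagents that add atoms: none
Why: Acylation of the Corey–Chaykovsky ylide by the acid chloride, followed by deprotonation of the acylsulfoxonium salt by a second equivalent of methylide, is the standard preparation of stabilised β-keto sulfoxonium ylides.

Step 3
Reactants: 3 3-methyl-2-(4-methylpent-4-en-1-yl)benzoic acid; 7 1-[dimethyl(oxo)-λ6-sulfanylidene]-3-methylbutan-2-one
Product: 9 7-methyl-8-(4-methylpent-4-en-1-yl)-3-(propan-2-yl)-1H-isochromen-1-one, via ortho-acylmethyl keto acid 8 (not isolated)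
Conditions: [Cp*RhCl2]2 (pentamethylcyclopentadienylrhodium dichloride dimer, trivalent rhodium, 2.5 mol %), AgSbF6 (10 mol %), NaOAc (0.5 equiv), (CF3)2CHOH, 60 °C, Ar
Reagents that add atoms: none
Why: Carboxylate-directed C–H activation at the only free ortho position, carbene transfer from the sulfoxonium ylide with loss of DMSO and protodemetalation should give keto acid 8, which lactonises through its enol with loss of water to the 3-substituted isocoumarin (rhodium-catalysed C–H acylmethylation/annulation of benzoic acids with sulfoxonium ylides).

Step 4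
Reactants: 9 7-methyl-8-(4-methylpent-4-en-1-yl)-3-(propan-2-yl)-1H-isochromen-1-one; 10 tributyl(methoxymethyl)stannane
Product: 13 2-methoxy-7-methyl-8-(4-methylpent-4-en-1-yl)-3-(propan-2-yl)naphthalen-1-ol, via methoxymethyllithium 11 (not isolated), via ring-opened diketone 12 (not isolated)
Conditions: 10 (1.1 equiv), n-BuLi (1.05 equiv), THF, −78 °C; then 9, −78 → 0 °C; then MeOH, NaOMe (0.2 equiv), rt → 50 °C, Ar; AcOH quench
Reagents that add atoms: none
Why: Methoxymethyllithium (from tin–lithium exchange) should add 1,2 to the lactone carbonyl C1 of 9, and the cyclic lithium hemiketal, which shields against a second addition at −78 °C, opens on warming with expulsion of the enolate oxygen to the 1,5-diketone 12; under methoxide the enolate of the new α-methoxy ketone then attacks the isopropyl ketone carbon, forming the C2–C3 bond, and E1cB loss of water plus tautomerisation of the C4 methylene give the aromatic naphtholate. The closest known reaction types are the carbanion-induced ring transformation of 2-pyranones and isocoumarins into arenes and the base-induced recyclisation of 1-alkyl-2-benzopyrylium salts into 1-naphthols, that is, organolithium acyl substitution on an enol lactone followed by intramolecular aldol condensation. The one ring that is closed, the carbocycle C1–C2–C3–C4–C4a–C8a, forms in the 6-(enolendo)-exo-trig mode, and no stereocentre is created because the product is a planar naphthol. The step needs chemoselectivity (a single addition) and regioselectivity in the condensation: the first is secured by the hemiketal resting state, the hindered 2,6-disubstituted aryl ketone and the use of one equivalent at low temperature; the second is secured by the substrate, since the benzylic C4 enolate could only close a four-membered ring and an aldol through the isopropyl methine gives an adduct that cannot dehydrate and reverts, so only the C2-to-C3 closure can aromatise and serve as the thermodynamic sink.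

Step 5
Reactants: 13 2-methoxy-7-methyl-8-(4-methylpent-4-en-1-yl)-3-(propan-2-yl)naphthalen-1-ol
Product: 14 2-methoxy-7-methyl-8-(4-methylpent-4-en-1-yl)-3-(propan-2-yl)naphthalene-1,4-dione
Conditions: (KSO3)2NO (Fremy's salt, 2.5 equiv), KH2PO4 (aq), acetone/H2O, rt
Reagents that add atoms: dipotassium nitrosodisulfonate (Fremy's salt), [K+].[K+].[O]N(S(=O)(=O)[O-])S(=O)(=O)[O-]
Why: In the Teuber oxidation the nitroxyl radical abstracts the phenolic hydrogen and a second equivalent delivers oxygen to the free para position C4 of the electron-rich 1-naphthol, which should give the 1,4-quinone and leave the isolated alkene untouched.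

Step 6
Reactants: 14 2-methoxy-7-methyl-8-(4-methylpent-4-en-1-yl)-3-(propan-2-yl)naphthalene-1,4-dione
Product: 15 2-hydroxy-7-methyl-8-(4-methylpent-4-en-1-yl)-3-(propan-2-yl)naphthalene-1,4-dione
Conditions: NaOH (2 M aq), THF/MeOH, 50 °C, Ar; then cold 1 M HCl to pH 3
Reagents that add atoms: sodium hydroxide, [Na+].[OH-]
Why: The 2-methoxyquinone is a vinylogous ester, so hydroxide should add at C2 and expel methoxide (addition–elimination), driven by formation of the stabilised anion of the acidic 2-hydroxyquinone.

Step 7
Reactants: 15 2-hydroxy-7-methyl-8-(4-methylpent-4-en-1-yl)-3-(propan-2-yl)naphthalene-1,4-dione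
Product: 16 7-methyl-8-(4-methylpent-4-en-1-yl)-1,4-dioxo-3-(propan-2-yl)-1,4-dihydronaphthalen-2-yl acetate (acetylsalvipisone)
Conditions: Ac2O, pyridine, DMAP (cat.), CH2Cl2, 0 °C → rt
Reagents that add atoms: acetic anhydride, CC(=O)OC(C)=O
Why: O-acylation of the acidic vinylogous carboxylic acid OH should give the enol acetate under mild basic conditions that affect neither the terminal alkene nor the quinone.

**Compound list**

1 | 2,3-dimethylbenzoic acid | Cc1cccc(C(=O)O)c1C | starting material
2 | 4-bromo-2-methylbut-1-ene | C=C(C)CCBr | starting material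
3 | 3-methyl-2-(4-methylpent-4-en-1-yl)benzoic acid | C=C(C)CCCc1c(C)cccc1C(=O)O | intermediate
4 | trimethylsulfoxonium iodide | C[S+](C)(C)=O.[I-] | starting material
5 | 2-methylpropanoyl chloride | CC(C)C(=O)Cl | starting material
6 | dimethylsulfoxonium methylide | C=S(C)(C)=O | intermediate
7 | 1-[dimethyl(oxo)-λ6-sulfanylidene]-3-methylbutan-2-one | CC(C)C(=O)C=S(C)(C)=O | intermediate
8 | 3-methyl-6-(3-methyl-2-oxobutyl)-2-(4-methylpent-4-en-1-yl)benzoic acid | C=C(C)CCCc1c(C)ccc(CC(=O)C(C)C)c1C(=O)O | intermediate
9 | 7-methyl-8-(4-methylpent-4-en-1-yl)-3-(propan-2-yl)-1H-isochromen-1-one | C=C(C)CCCc1c(C)ccc2C=C(C(C)C)OC(=O)c12 | intermediate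
10 | tributyl(methoxymethyl)stannane | CCCC[Sn](CCCC)(CCCC)COC | starting material
11 | methoxymethyllithium | [Li]COC | intermediate
12 | 1-[2-(methoxyacetyl)-4-methyl-3-(4-methylpent-4-en-1-yl)phenyl]-3-methylbutan-2-one | C=C(C)CCCc1c(C)ccc(CC(=O)C(C)C)c1C(=O)COC | intermediate
13 | 2-methoxy-7-methyl-8-(4-methylpent-4-en-1-yl)-3-(propan-2-yl)naphthalen-1-ol | C=C(C)CCCc1c(C)ccc2cc(C(C)C)c(OC)c(O)c12 | intermediate
14 | 2-methoxy-7-methyl-8-(4-methylpent-4-en-1-yl)-3-(propan-2-yl)naphthalene-1,4-dione | C=C(C)CCCc1c(C)ccc2c1C(=O)C(OC)=C(C(C)C)C2=O | intermediate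
15 | 2-hydroxy-7-methyl-8-(4-methylpent-4-en-1-yl)-3-(propan-2-yl)naphthalene-1,4-dione | C=C(C)CCCc1c(C)ccc2c1C(=O)C(O)=C(C(C)C)C2=O | intermediate
16 | 7-methyl-8-(4-methylpent-4-en-1-yl)-1,4-dioxo-3-(propan-2-yl)-1,4-dihydronaphthalen-2-yl acetate (acetylsalvipisone) | C=C(C)CCCc1c(C)ccc2c1C(=O)C(OC(C)=O)=C(C(C)C)C2=O | target

**Step count and risks**

Total step count: 7 (steps 1–7; step 2 prepares the ylide on a side branch).
Longest linear sequence: 6 steps (1 → 3 → 9 → 13 → 14 → 15 → 16, that is steps 1, 3, 4, 5, 6 and 7).

Steps most likely to fail: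

Step 4. The unstabilised organolithium may add a second time to the aryl ketone once the hemiketal opens, or the aldol condensation onto the hindered isopropyl ketone may stall at the open-chain stage. The fallback sets out from 9 and comes back at 13. The lactone 9 is acylated instead by a stabilised carbanion, lithiated diethyl (methoxymethyl)phosphonate (LiN(iPr)2, THF, −78 °C, 2 equiv). Its β-keto phosphonate product is deprotonated in the flask and so cannot add twice; this gives diethyl {1-methoxy-2-[3-methyl-6-(3-methyl-2-oxobutyl)-2-(4-methylpent-4-en-1-yl)phenyl]-2-oxoethyl}phosphonate F1. NaH in THF (or K2CO3 with 18-crown-6) should then close the same ring bond by intramolecular Horner–Wadsworth–Emmons olefination onto the isopropyl ketone, and enolisation of the cyclised product delivers 13.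

Step 3. The terminal 1,1-disubstituted alkene may isomerise under the cationic metal and fluorinated alcohol, the ylide may esterify the acid oxygen instead of functionalising the C–H bond, or cyclodehydration of the keto acid may be incomplete. The fallback sets out from 1 (with 2) and comes back at 9. Iodine is introduced before any alkene is present: carboxylate-directed ortho-iodination of 1 with Pd(OAc)2 (palladium diacetate, divalent palladium, cat.), PhI(OAc)2 and I2 in DMF should give 6-iodo-2,3-dimethylbenzoic acid F2. Lateral lithiation (LiN(iPr)2, 2.2 equiv, THF, −78 °C) and alkylation with 2 then give 6-iodo-3-methyl-2-(4-methylpent-4-en-1-yl)benzoic acid F3. Coupling of F3 with 3-methylbut-1-yne under Pd(PPh3)4 (zerovalent palladium), ZnCl2 and Et3N in DMF (tandem Sonogashira-type coupling and 6-endo-dig lactonisation, neutral to basic throughout) gives 9.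

Step 1. The strongly basic dianion may eliminate HBr from the homoallylic bromide (its β-hydrogens are allylic) instead of substituting it, and double alkylation at the benzylic carbon may occur. The fallback sets out from 1 and comes back at 3. The dianion of 1 is alkylated with 2-(2-bromoethyl)-2-methyl-1,3-dioxolane, which has no allylic β-hydrogens, to give 3-methyl-2-[3-(2-methyl-1,3-dioxolan-2-yl)propyl]benzoic acid F4. Aqueous HCl in THF removes the ketal while no alkene is present and gives 3-methyl-2-(4-oxopentyl)benzoic acid F5. Wittig methylenation of the carboxylate with excess Ph3P=CH2 (from Ph3PCH3Br and KOtBu, THF) gives 3.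

**Further compounds**

F1 | step 4 | diethyl {1-methoxy-2-[3-methyl-6-(3-methyl-2-oxobutyl)-2-(4-methylpent-4-en-1-yl)phenyl]-2-oxoethyl}phosphonate | C=C(C)CCCc1c(C)ccc(CC(=O)C(C)C)c1C(=O)C(OC)P(=O)(OCC)OCC
F2 | step 3 | 6-iodo-2,3-dimethylbenzoic acid | Cc1ccc(I)c(C(=O)O)c1C
F3 | step 3 | 6-iodo-3-methyl-2-(4-methylpent-4-en-1-yl)benzoic acid | C=C(C)CCCc1c(C)ccc(I)c1C(=O)O
F4 | step 1 | 3-methyl-2-[3-(2-methyl-1,3-dioxolan-2-yl)propyl]benzoic acid | Cc1cccc(C(=O)O)c1CCCC2(C)OCCO2
F5 | step 1 | 3-methyl-2-(4-oxopentyl)benzoic acid | Cc1cccc(C(=O)O)c1CCCC(C)=O
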